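X charged per L charged is 2.50 in the west run and 5.00 in the south-east run, which holds the same L and twice the X, and I counted turnovers against that ratio. The south run repeats the west charge, so its E at 24 min is the west run carried further.

| flask | L | X | time |
|---|---|---|---|
| west | 0.400 M | 1.00 M |  |
| north-east | 0.200 M | 0.800 M |  |
| south-east | 0.400 M | 2.00 M |  |
| south | 0.400 M | 1.00 M | 24 min |

| run | time / min | [E] / M |
|---|---|---|
| west run | 0.32 | 0.0364 |
| west run | 0.55 | 0.0564 |
| west run | 0.95 | 0.0903 |
| west run | 1.6 | 0.1296 |
| west run | 2.8 | 0.1755 |
| west run | 4.7 | 0.2129 |
| west run | 8.1 | 0.2399 |
| north-east run | 0.32 | 0.0144 |
| north-east run | 0.55 | 0.0232 |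
| north-east run | 0.95 | 0.0398 |
| north-east run | 1.6 | 0.0582 |
| north-east run | 2.8 | 0.0818 |
| north-east run | 4.7 | 0.1059 |
| north-east run | 8.1 | 0.1206 |
| south-east run | 0.32 | 0.0677 |
| south-east run | 0.55 | 0.1054 |
| south-east run | 0.95 | 0.1529 |
| south-east run | 1.6 | 0.2007 |
| south-east run | 2.8 | 0.2380 |
| south-east run | 4.7 | 0.2397 |
| south-east run | 8.1 | 0.2010 |

(standard deviation of a reading: 0.001 M)

- Overall: L + X -> E.
- Constant volume, constant temperature.
- A reading of a species includes what of it is bound.
- "The second partner" is X.
- An order is taken over about fifteen percent of the charge, up and down.

1. reaction order in [X] at the outset, round the charge of the west run, defined at two percent of the L turned into E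
2. reaction order in [L] at the outset, round the charge of the west run, defined at two percent of the L turned into E (one fixed amount of E, the same in the runs compared)
3. E in the south run at 24 min, as a share of the L charged

At 8.1 min the west run read 60.0 % of its L as E and was still rising, while the south-east run read 50.2 %, down from 59.9 % at 4.7 min. Both runs passed through about the same E, near 43.9 % of the L charged. I took the rate as first order in X, so the ratio of their slopes there gave the ratio of their X, and I took the difference between those two amounts of X to be that of the charges. In fractions of the L charged, I read:

slope ratio, south-east over west = 2.74

X left in the west run at that E = 1.44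

X spent per E in hand = 2.42

That reading lies nearer two than one. I therefore assumed two X per L turned, with the excess being E already lost, and one further X for each E lost. The spare X, the X per L charged that remains after the whole L has been paid for, then follows:

west spare = 0.500; south-east spare = 3.00

Losing the whole of the E would take one X per L charged. The south-east spare covers that, but the west spare falls short, so on this count X is the limiting reagent of the west chain. If the L turned completely and the X were used up, the west run would hold 50.0 % as E. I placed the south run between that share and the 60.0 % already read.

The forecast gave orders of 0.97 in X and 1 in L, and 35 % for the south run, with the loss of E “only weakly dependent on X”. My range lay above its share.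

The flask gives orders of 1.0 and 1.0, and 57.9 %.

    L + X → E + Q (0.3120 M⁻¹ min⁻¹)
    E + X → J (0.08700 M⁻¹ min⁻¹)
    X + Q ⇌ XQ, settled at all times (196.0 M⁻¹)

The south run's 57.9 % lies above the 50.0 % of my count and below the west reading. My two X per L match the X of the first step plus the X held as XQ, and on my count the spare of 0.500 is the X left for E + X → J once the whole L has turned. The same south run without that step gives 94.7 % against 57.9 %, so that step is the main reason for the E missing: it takes 37 percentage points, which is 87 % of what is missing.

(The earlier runs and the new flask are calculated for substances that don't exist; scatter was added.)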